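The earlier runs and the new flask are calculated with constants of no real substance; noise was put on by code.

We read these flasks at 20 h, so the useful question is how many half-lives of starting material fit into that time, and how much of what is lost stays as target.

the same everywhere: free catalyst 48 mM
- birch: starting material 0.22 M; partner 0.24 M; run made earlier
- elm: starting material 0.64 M; partner 0.24 M; run made earlier
- beta: starting material 0.15 M; partner 0.240 M; time 20 h
- alpha: starting material 0.25 M; partner 0.240 M; time 20 h
- zeta: starting material 0.40 M; partner 0.240 M; time 20 h
- theta: starting material 0.50 M; partner 0.240 M; time 20 h

- birch (time / h: target / %, starting material / %): 2.50: 8, 84; 5.00: 16, 74; 8.00: 24, 63; 10.0: 30, 52; 12.0: 36, 44; 15.0: 40, 35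
- elm (time / h: target / %, starting material / %): 1.00: 0, 98; 2.50: 6, 93; 5.00: 7, 85; 8.00: 11, 74; 10.0: 7, 67; 15.0: 10, 52

(each reading ± 2 percentage points)

- percent here means starting material units held: one side product counts as two
- steps that have been proposed: starting material + catalyst intermediate A -> catalyst intermediate B; starting material + target -> side product; catalyst intermediate B -> free catalyst + target; partner + free catalyst -> catalyst intermediate A
- "hardly changes" means that all values lie within two and a half points (for a concentration: within two and a half percent of the largest)

* [target] at the end for beta, alpha, zeta, theta, in this order
* the shape of the row from first to last (falls all the way / rises all the way / rises, then falls / hardly changes / falls, then rises)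

We count the rate as a half-life. Birch holds 35% of its starting material at 15.0 h, which gives an average half-life of 9.90 h. Elm holds 52% at 15.0 h, which gives 15.9 h. The charge of elm is 2.91 times that of birch, and its half-life reads longer by a factor of 1.61. The half-life thus grows by 3.14 h for each birch charge of starting material added; we call this the lengthening per charge, and we take it as a straight line through these two readings.

The selectivity, here the target held per unit of starting material lost, differs as well. At 15.0 h the reading is 0.615 in birch but 0.208 in elm, lower by a factor of 2.96. We draw a straight line here too, with slope 0.969 L mol⁻¹, and carry it unchanged to the later time.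

For theta the line gives:

half-life = 13.9 h

half-lives in the run = 1.44

starting material left = 36.9%

Multiplying the charge, the fraction lost and the selectivity at each charge gives our row:

0.0809 M, 0.108 M, 0.118 M, 0.109 M

The forecast gives 0.072 M, 0.091 M, 0.088 M, 0.076 M, and its shape is rises, then falls: “the target passes through a shallow maximum”. Our row has the same shape, but its top of 0.118 M, at zeta, is higher than the forecast's top of 0.091 M, at alpha.

The flask gives 0.0871 M, 0.109 M, 0.108 M, 0.0965 M, so the shape is rises, then falls.

    starting material + catalyst intermediate A → catalyst intermediate B (k = 6.28 × 10⁻⁴ L mol⁻¹ s⁻¹)
    starting material + target → side product (k = 8.36 × 10⁻⁵ L mol⁻¹ s⁻¹)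
    catalyst intermediate B → free catalyst + target (k = 1.45 × 10⁻⁴ s⁻¹)
    partner + free catalyst → catalyst intermediate A (k = 0.00285 L mol⁻¹ s⁻¹)

At the end, theta holds 35.4% of its starting material, where our count of 1.44 half-lives gave 36.9%. The same lengthening of 3.14 h per birch charge puts the half-life of zeta at 12.5 h. That makes 1.60 half-lives in 20 h and leaves 33.0%, and zeta ends with 29.5%.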